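**Assumption.** The absolute configuration is taken exactly as written in the SMILES. Atoms are numbered along the SMILES (eunicellane-type): C19H2=C7, C6, C5, C4, C3(C18H3), O, C16, C15(C17H3), C14, C13, C12(O-octanoyl), C11(C20H3)(OH), C10, C1, C2, O, C9, C8. This gives 1S,2S,3S,9S,10R,11R,12S,14S,15R, which places the C14 side chain as in (R)-carvone.

## Analysis of the target

The target 32 is a tetracyclic 2,11-cyclized cembranoid ether. Ring A is a cyclohexane (C1, C10–C14), ring B a tetrahydrofuran (C1, C2, O, C9, C10), ring C an oxonane (C2–C9 plus the same oxygen) and ring D an oxepane (C1, C2, C3, O, C16, C15, C14). Rings B and C together form an 11-oxabicyclo[6.2.1]undecane, in which the oxygen bridges a ten-membered carbocycle (C1–C10).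

There are nine stereocentres. H1 and H10 are cis; C3 and C8 lie on the same face of ring B; the C14–C15 bond is trans to C1–C2; C3 is a quaternary ether carbon; C15 is an exocyclic methyl-bearing centre. On ring A the C11 hydroxyl and the C12 octanoate are cis to each other and anti to the C10–C9 bond.

Two features invite the strategy. First, C9 is a methine bonded only to the bridging oxygen, C8 and C10. If both of its C–C bonds are removed it is a formate-level carbon, and rings B and C vanish together. Second, the cis C11-OH/C12-O-acyl pair sits exactly where a C11 cation, formed when C10 attacks C9, can be trapped by the ester itself.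

The sensitive groups are the 1,1-disubstituted C7=C19 alkene (acid isomerization), the tertiary C11 alcohol next to a secondary ester (acyl shift, elimination), and the octanoate (strong nucleophiles, hydrides, some transition metals while it is still allylic). The hard parts are the medium ring bridged by ring B, the contiguous array C15–C14–C1–C2–C3, and keeping the number of oxygen-differentiation steps low.

## Retrosynthetic reasoning

**32 ⇒ 29 (cut C9–C10, C9–C8 and the C11–O bond).** Both carbon bonds of C9 are cut, so C9 becomes the central carbon of the mixed orthoformate 29 and rings B and C disappear in one operation. No other pair of cuts removes both bridged rings and leaves a precursor without a medium ring. Forward, a C9 dialkoxycarbenium ion must be attacked by C10 of the C10=C11 alkene (ring B). The C11 cation must be trapped by the C12 octanoate, which delivers the C11 oxygen cis to C12–O. The C9 oxocarbenium ion generated next must be attacked by C8 of an allylsilane, which closes ring C and leaves the C7=C19 alkene. C9, C10 and C11 are set together.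

**29 ⇒ 27 + 28 ⇒ 26.** The orthoformate is made by alkoxy exchange of the C2 alcohol 27 with trimethyl orthoformate 28. The allylsilane is cut at C7–C19 back to the bromoalkene 26. It is introduced late because a 1,1-disubstituted allylsilane alkene would not survive the hydroboration that sets C15.

**26 ⇒ 25 ⇒ 23.** Ring D is cut at the C16–O bond, not at C3–O. C3 can then be carried as a preformed quaternary stereocentre, and the ring closes by SN2 at a primary carbon (via triflate 24). The C2 oxygen is masked as a TBS ether so that the six-membered ether cannot form.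

**23 ⇒ 21.** C15 and the C16 oxygen come from hydroboration of the carvone isopropenyl group. The bulky C1 side chain next to C14 provides the facial bias that bare carvone lacks, so this step follows the fragment union.

**21 ⇒ 19 + 20 ⇒ 17.** The octanoate is installed by Mitsunobu inversion of the allylic alcohol 19, which corrects C12 and puts the participating group of the key step in place. 19 comes from the epoxy ketone 17 by Wharton transposition, which turns the carvone carbonyl carbon into the nucleophilic alkene carbon C10.

**17 ⇒ 13 + 11.** The only C–C bond between the two halves, C1–C2, is an aldol bond between the α′-enolate of carvone oxide 13 (from (R)-carvone 12) and the α-silyloxy aldehyde 11. Carvone supplies C1, C10–C17 and C20 with C14 already set; the aldol sets C1 and C2.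

**11 ⇒ 10 ⇒ 9 ⇒ 8 ⇒ 6 + 3.** The quaternary centre C3 is cut at C3–C4. It comes from (R)-lactic acid 4 by alkylation of the dioxolanone 6 (made with pivalaldehyde 5) with the iodide 3, which is made from 5-iodopent-1-yne 1.

## Alternatives that were turned down

**Alternative 1:** (textbook) Disconnect C5=C6 by ring-closing metathesis and C1–C10 plus C13–C14 by intramolecular Diels–Alder reaction. The forward key step is the cycloaddition of the oxonene tetraene A1 (2-silyloxydiene at C9, enone at C2), which builds ring A last. It was turned down on step economy. The cycloadduct carries a C11=C12 enol ether and a C15 ketone, so the C11 carbinol, the cis C12 ester, C15/C16, the C7 methylene, saturation of C5=C6 beside other alkenes, and ring D all remain to be done after the key step. Before it, C2, C3 and C9 need separate auxiliary-controlled enolate steps. The C14 configuration also depends on an exo transition state enforced only by the tether.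

**Alternative 2:** Disconnect C1–C2 and C2–O by a Prins cyclization–pinacol shift of the carvone-derived dienyl diol A2, giving the angular aldehyde A3, then close ring C at C6–C7 by a Nozaki–Hiyama–Kishi reaction. It was turned down because the key step creates problems the target does not have. The pinacol shift leaves a formyl group on C10 that must be excised. The ring closure leaves a C6 hydroxyl whose removal next to C7=C19 risks allylic transposition. C11/C12 remain an alkene, so the cis hydroxy ester needs late dihydroxylation and selective acylation. The carvone oxygen is discarded.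

**Alternative 3:** Disconnect C5–C6 with scission of a C3–C8 bond: anionic oxy-Cope ring expansion of the oxanorbornane divinyl carbinol A4. This would turn a [2.2.1] bicycle into the [6.2.1] bicycle in one step and leave a C3 ketone and a C7 allylsilane. It was turned down because the precursor is harder than the product. A4 needs ring A fused on the exo face (H1 and H10 endo). A furan Diels–Alder reaction with a trisubstituted cyclohexene is an unreactive, reversible pairing, and hydrogenation of a tetrahydroisobenzofuran cycloadduct adds hydrogen from the exo face and gives the wrong C1/C10 configuration. The α-alkenyl ketone on the way to A4 is prone to conjugation. C3 and C11/C12 would still have to be set in a flexible ten-membered ring.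

Key step: step 16

## Route

Step 1
Reactants: 1 5-iodopent-1-yne
Product: 3 2-bromo-5-iodopent-1-ene, via bromoalkenylborane 2 (not isolated)
Conditions: B-bromo-9-BBN, CH2Cl2, 0 °C; then AcOH, 0 °C to rt
Reagents that add atoms: B-bromo-9-borabicyclo[3.3.1]nonane, BrB1C2CCCC1CCC2
Why: Syn bromoboration of the terminal alkyne puts bromine on the internal carbon and protonolysis of the alkenyl–boron bond gives the 2-bromo-1-alkene; the primary iodide is inert to the haloborane.

Step 2
Reactants: 4 (R)-lactic acid; 5 pivalaldehyde
Product: 6 (2R,5R)-2-tert-butyl-5-methyl-1,3-dioxolan-4-one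
Conditions: TsOH (cat.), H2SO4 (cat.), pentane, reflux with water separator; recrystallization
Reagents that add atoms: none
Why: Acid-catalysed acetalization of the α-hydroxy acid; the cis acetal is the major, crystalline isomer and stores the lactate configuration in the acetal carbon (self-regeneration of stereocentres).

Step 3
Reactants: 6 (2R,5R)-2-tert-butyl-5-methyl-1,3-dioxolan-4-one; 3 2-bromo-5-iodopent-1-ene
Product: 8 (2R,5S)-5-(4-bromopent-4-en-1-yl)-2-tert-butyl-5-methyl-1,3-dioxolan-4-one, via lithium enolate 7 (not isolated)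
Conditions: LDA, THF, −78 °C; then 3, DMPU, −78 to −30 °C
Reagents that add atoms: none
Why: Enolate alkylation of the dioxolanone; the tert-butyl group shields one face, so the iodide enters trans to it and the quaternary centre (later C3) forms with the alkyl chain in the place of the former hydrogen.

Step 4
Reactants: 8 (2R,5S)-5-(4-bromopent-4-en-1-yl)-2-tert-butyl-5-methyl-1,3-dioxolan-4-one
Product: 9 methyl (S)-6-bromo-2-hydroxy-2-methylhept-6-enoate
Conditions: NaOMe (cat.), MeOH, 0 °C to rt
Reagents that add atoms: methanol, CO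
Why: Methanolysis of the acylal lactone releases pivalaldehyde and the tertiary α-hydroxy ester without touching the quaternary centre.

Step 5
Reactants: 9 methyl (S)-6-bromo-2-hydroxy-2-methylhept-6-enoate
Product: 10 methyl (S)-6-bromo-2-methyl-2-(trimethylsilyloxy)hept-6-enoate
Conditions: 1-(trimethylsilyl)imidazole, CH2Cl2, rt
Reagents that add atoms: 1-(trimethylsilyl)imidazole, C[Si](C)(C)n1ccnc1
Why: O-silylation of the tertiary alcohol with a strong silyl donor; the TMS ether is chosen because it can later be removed beside a secondary TBS ether.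

Step 6
Reactants: 10 methyl (S)-6-bromo-2-methyl-2-(trimethylsilyloxy)hept-6-enoate
Product: 11 (S)-6-bromo-2-methyl-2-(trimethylsilyloxy)hept-6-enal
Conditions: DIBAL-H, CH2Cl2, −78 °C; aqueous Rochelle salt
Reagents that add atoms: none
Why: Partial reduction of an α-silyloxy ester stops at the aluminium hemiacetal at low temperature and gives the aldehyde on work-up; the α-carbon is quaternary and cannot epimerize.

Step 7
Reactants: 12 (R)-carvone
Product: 13 (1R,4R,6R)-1-methyl-4-(prop-1-en-2-yl)-7-oxabicyclo[4.1.0]heptan-2-one
Conditions: 30% H2O2, NaOH (aq.), MeOH, 0 °C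
Reagents that add atoms: hydrogen peroxide, OO
Why: Weitz–Scheffer nucleophilic epoxidation of the enone; hydroperoxide adds to the β-carbon (later C12) anti to the isopropenyl group, so the epoxide is trans to it.

Step 8
Reactants: 13 (1R,4R,6R)-1-methyl-4-(prop-1-en-2-yl)-7-oxabicyclo[4.1.0]heptan-2-one; 11 (S)-6-bromo-2-methyl-2-(trimethylsilyloxy)hept-6-enal
Product: 17 (1R,3R,4R,6R)-3-[(1S,2S)-6-bromo-1-(tert-butyldimethylsilyloxy)-2-hydroxy-2-methylhept-6-en-1-yl]-1-methyl-4-(prop-1-en-2-yl)-7-oxabicyclo[4.1.0]heptan-2-one, via lithium enolate 14 (not isolated), via lithium aldolate 15 (not isolated), via bis-silyl ether 16 (not isolated)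
Conditions: LDA, THF, −78 °C; 11, −78 °C; TBSOTf, −78 to −40 °C; then citric acid, MeOH, rt
Reagents that add atoms: tert-butyldimethylsilyl trifluoromethanesulfonate, CC(C)(C)[Si](C)(C)OS(=O)(=O)C(F)(F)F
Why: Aldol addition of the kinetic α′-enolate: the aldehyde approaches anti to the adjacent isopropenyl group (sets C1), and the closed Zimmerman–Traxler chair of the ring (E)-enolate gives the 1,2-anti adduct (sets C2, the configuration the target needs), while the α-silyloxy centre of 11 has only a weak Felkin bias because its two carbon substituents are of similar size; silylation of the aldolate blocks retro-aldol and mild acid removes only the tertiary TMS ether.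

Step 9
Reactants: 17 (the epoxy ketone of step 8)
Product: 19 (1R,4R,5R)-4-[(1S,2S)-6-bromo-1-(tert-butyldimethylsilyloxy)-2-hydroxy-2-methylhept-6-en-1-yl]-2-methyl-5-(prop-1-en-2-yl)cyclohex-2-en-1-ol, via hydrazone 18 (not isolated)
Conditions: N2H4·H2O, AcOH (cat.), MeOH, 0 °C to rt, under argon
Reagents that add atoms: none
Why: Wharton transposition: the epoxy hydrazone opens to a vinyl diazene that loses nitrogen, which moves the alkene to C10=C11 and leaves the epoxide oxygen as the C12 alcohol with its configuration retained (trans to the C14 substituent).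

Step 10
Reactants: 19 (the allylic alcohol of step 9); 20 octanoic acid
Product: 21 (1S,4R,5R)-4-[(1S,2S)-6-bromo-1-(tert-butyldimethylsilyloxy)-2-hydroxy-2-methylhept-6-en-1-yl]-2-methyl-5-(prop-1-en-2-yl)cyclohex-2-en-1-yl octanoate
Conditions: PPh3, DIAD, toluene, 0 °C to rt
Reagents that add atoms: none
Why: Mitsunobu esterification inverts the allylic carbinol C12, so the octanoate becomes cis to the C14 side chain; the tertiary C3 alcohol does not react, and the ester of the target is now in place to serve as the participating group.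

Step 11
Reactants: 21 (the octanoate of step 10)
Product: 23 (1S,4S,5S)-4-[(1S,2S)-6-bromo-1-(tert-butyldimethylsilyloxy)-2-hydroxy-2-methylhept-6-en-1-yl]-5-[(2R)-1-hydroxypropan-2-yl]-2-methylcyclohex-2-en-1-yl octanoate, via alkylborane 22 (not isolated)
Conditions: 9-BBN, THF, 0 °C to rt; then 30% H2O2, pH 7 phosphate buffer, 0 °C
Reagents that add atoms: hydrogen peroxide, OO
Why: Hydroboration–oxidation; 9-BBN selects the 1,1-disubstituted isopropenyl alkene over the trisubstituted ring alkene and the deactivated bromoalkene, and in the conformer with C14–H eclipsing the C15=C16 bond (minimized allylic strain) boron is delivered anti to the bulkier ring carbon C1, which gives 15R; buffered oxidation spares the ester.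

Step 12
Reactants: 23 (the diol of step 11)
Product: 25 (1R,4S,5S,5aS,8S,9aS)-4-(4-bromopent-4-en-1-yl)-5-(tert-butyldimethylsilyloxy)-1,4,7-trimethyl-1,2,4,5,5a,8,9,9a-octahydro-3-benzoxepin-8-yl octanoate, via primary triflate 24 (not isolated)
Conditions: Tf2O, 2,6-lutidine, CH2Cl2, −78 °C to rt
Reagents that add atoms: none
Why: The primary alcohol is triflated selectively and displaced by the tertiary C3 hydroxyl (SN2, 7-exo-tet), which closes the oxepane without touching a stereocentre; the TBS ether on the C2 oxygen prevents formation of the six-membered ether.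

Step 13
Reactants: 25 (the oxepane silyl ether of step 12)
Product: 26 (1R,4S,5S,5aS,8S,9aS)-4-(4-bromopent-4-en-1-yl)-5-hydroxy-1,4,7-trimethyl-1,2,4,5,5a,8,9,9a-octahydro-3-benzoxepin-8-yl octanoate
Conditions: HF·pyridine, pyridine, THF, 0 °C to rt
Reagents that add atoms: none
Why: Buffered fluoride cleavage of the secondary TBS ether; the ester, the tertiary ether and the bromoalkene are stable, and the step is placed before the allylsilane is made so that the silane never meets fluoride.

Step 14
Reactants: 26 (the bromoalkene alcohol of step 13)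
Product: 27 (1R,4S,5S,5aS,8S,9aS)-5-hydroxy-1,4,7-trimethyl-4-{4-[(trimethylsilyl)methyl]pent-4-en-1-yl}-1,2,4,5,5a,8,9,9a-octahydro-3-benzoxepin-8-yl octanoate
Conditions: Me3SiCH2MgCl, Fe(acac)3 (cat.), THF–NMP, −20 to 0 °C
Reagents that add atoms: (trimethylsilyl)methylmagnesium chloride, C[Si](C)(C)C[Mg]Cl
Why: Iron-catalysed Kumada-type coupling of the 2-bromo-1-alkene with a Grignard reagent that has no β-hydrogen gives the 2-substituted allylsilane; at low temperature the coupling outruns addition to the octanoate, and iron is used because zerovalent palladium could ionize the allylic ester.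

Step 15
Reactants: 27 (the allylsilane alcohol of step 14); 28 trimethyl orthoformate
Product: 29 (1R,4S,5S,5aS,8S,9aS)-5-(dimethoxymethoxy)-1,4,7-trimethyl-4-{4-[(trimethylsilyl)methyl]pent-4-en-1-yl}-1,2,4,5,5a,8,9,9a-octahydro-3-benzoxepin-8-yl octanoate
Conditions: PPTS (cat.), neat 28, 40 °C, reduced pressure; concentrated and used crude
Reagents that add atoms: none
Why: Acid-catalysed alkoxy exchange of the orthoester, driven by removal of methanol; pyridinium tosylate is too weak an acid to ionize the orthoester towards the allylsilane or to protodesilylate it.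

Step 16
Reactants: 29 (the mixed orthoformate of step 15)
Product: 32 the target, (1S,2S,3S,9S,10R,11R,12S,14S,15R)-configured tetracyclic C12 octanoate (CNP0286133.1), via methoxytetrahydrofuran dioxolanylium triflate 30 (not isolated), via tetracyclic dioxolanylium triflate 31 (not isolated)
Conditions: TMSOTf, 2,6-di-tert-butyl-4-methylpyridine, CH2Cl2 (high dilution), −78 to −20 °C; H2O–THF then NaHCO3; DBU (cat.), CH2Cl2, rt
Reagents that add atoms: water, O
Why: Proposed new method: TMSOTf should ionize the mixed orthoformate to the alkoxy(methoxy)carbenium ion at C9, which C10 of the trisubstituted C10=C11 alkene attacks in a 5-exo, Markovnikov Prins closure of the tetrahydrofuran (closest known types: Prins cyclizations of homoallylic alcohols that give tetrahydrofurans when the distal alkene carbon is the more substituted one, and Lewis acid additions of orthoformates to alkenes and allylsilanes). The tertiary C11 cation is captured on the opposite face by the carbonyl oxygen of the C12 octanoate (anchimeric formation of a 1,3-dioxolan-2-ylium ion, as in the Woodward–Prévost cis-hydroxylation), so that C10 is set by the three-atom tether from C1 (cis ring fusion) and C11 by anti addition with oxygen delivered syn to C12–O, giving 30. The remaining methoxy group on C9 is then ionized to the cyclic oxocarbenium ion, which C8 of the 2-substituted allylsilane attacks (intramolecular Hosomi–Sakurai reaction of a 2-alkoxytetrahydrofuran), closing the nine-membered oxonane (ten-membered carbocycle) by C–C bond formation exo to the C9=O+ bond and creating the C7=C19 alkene with loss of the silyl group, giving 31. C9 is set by the tether, which can reach only the convex face cis to C3, and both C9 epimers of 30 converge on the same planar cation. Water opens the dioxolanylium ion to the cis hydroxy ester and DBU lets the acyl group settle on the less hindered secondary C12 oxygen. The selectivities needed are 5-exo over 6-endo attack (tertiary against secondary cation), ring closure before intermolecular allylation (high dilution) and Prins closure before ionization of the allylic ester (low temperature); if the allylsilane attacks the first carbenium ion before the alkene does, the nine-membered cyclic acetal so formed ionizes again and a transannular Prins closure leads to the same 31.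

## Compound list

1 | 5-iodopent-1-yne | C#CCCCI | starting material
2 | B-[(Z)-2-bromo-5-iodopent-1-en-1-yl]-9-borabicyclo[3.3.1]nonane | Br/C(CCCI)=C\B1C2CCCC1CCC2 | intermediate (not isolated)
3 | 2-bromo-5-iodopent-1-ene | C=C(Br)CCCI | intermediate
4 | (R)-lactic acid | C[C@@H](O)C(=O)O | starting material
5 | pivalaldehyde | CC(C)(C)C=O | starting material
6 | (2R,5R)-2-tert-butyl-5-methyl-1,3-dioxolan-4-one | C[C@H]1O[C@@H](C(C)(C)C)OC1=O | intermediate
7 | lithium (2R)-2-tert-butyl-5-methyl-1,3-dioxol-4-olate | CC1=C(O[Li])O[C@H](C(C)(C)C)O1 | intermediate (not isolated)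
8 | (2R,5S)-5-(4-bromopent-4-en-1-yl)-2-tert-butyl-5-methyl-1,3-dioxolan-4-one | C=C(Br)CCC[C@]1(C)O[C@@H](C(C)(C)C)OC1=O | intermediate
9 | methyl (S)-6-bromo-2-hydroxy-2-methylhept-6-enoate | C=C(Br)CCC[C@](C)(O)C(=O)OC | intermediate
10 | methyl (S)-6-bromo-2-methyl-2-(trimethylsilyloxy)hept-6-enoate | C=C(Br)CCC[C@](C)(O[Si](C)(C)C)C(=O)OC | intermediate
11 | (S)-6-bromo-2-methyl-2-(trimethylsilyloxy)hept-6-enal | C=C(Br)CCC[C@](C)(O[Si](C)(C)C)C=O | intermediate
12 | (R)-carvone | C=C(C)[C@@H]1CC=C(C)C(=O)C1 | starting material
13 | (1R,4R,6R)-1-methyl-4-(prop-1-en-2-yl)-7-oxabicyclo[4.1.0]heptan-2-one (epoxide trans to isopropenyl) | C=C(C)[C@H]1CC(=O)[C@]2(C)O[C@@H]2C1 | intermediate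
14 | lithium (1R,4R,6R)-1-methyl-4-(prop-1-en-2-yl)-7-oxabicyclo[4.1.0]hept-2-en-2-olate | C=C(C)[C@H]1C=C(O[Li])[C@]2(C)O[C@@H]2C1 | intermediate (not isolated)
15 | lithium C2 alkoxide of the aldol adduct of 13 and 11 (C3 OTMS; configuration as in 17) | C=C(Br)CCC[C@](C)(O[Si](C)(C)C)[C@@H](O[Li])[C@@H]1C(=O)[C@]2(C)O[C@@H]2C[C@H]1C(C)=C | intermediate (not isolated)
16 | C2 OTBS, C3 OTMS bis-silyl ether of the aldol adduct (configuration as in 17) | C=C(Br)CCC[C@](C)(O[Si](C)(C)C)[C@@H](O[Si](C)(C)C(C)(C)C)[C@@H]1C(=O)[C@]2(C)O[C@@H]2C[C@H]1C(C)=C | intermediate (not isolated)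
17 | (1R,3R,4R,6R)-3-[(1S,2S)-6-bromo-1-(tert-butyldimethylsilyloxy)-2-hydroxy-2-methylhept-6-en-1-yl]-1-methyl-4-(prop-1-en-2-yl)-7-oxabicyclo[4.1.0]heptan-2-one | C=C(Br)CCC[C@](C)(O)[C@@H](O[Si](C)(C)C(C)(C)C)[C@@H]1C(=O)[C@]2(C)O[C@@H]2C[C@H]1C(C)=C | intermediate
18 | C10 hydrazone of 17 | C=C(Br)CCC[C@](C)(O)[C@@H](O[Si](C)(C)C(C)(C)C)[C@@H]1C(=NN)[C@]2(C)O[C@@H]2C[C@H]1C(C)=C | intermediate (not isolated)
19 | (1R,4R,5R)-4-[(1S,2S)-6-bromo-1-(tert-butyldimethylsilyloxy)-2-hydroxy-2-methylhept-6-en-1-yl]-2-methyl-5-(prop-1-en-2-yl)cyclohex-2-en-1-ol | C=C(Br)CCC[C@](C)(O)[C@@H](O[Si](C)(C)C(C)(C)C)[C@@H]1C=C(C)[C@H](O)C[C@H]1C(C)=C | intermediate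
20 | octanoic acid | CCCCCCCC(=O)O | starting material
21 | (1S,4R,5R)-4-[(1S,2S)-6-bromo-1-(tert-butyldimethylsilyloxy)-2-hydroxy-2-methylhept-6-en-1-yl]-2-methyl-5-(prop-1-en-2-yl)cyclohex-2-en-1-yl octanoate | C=C(Br)CCC[C@](C)(O)[C@@H](O[Si](C)(C)C(C)(C)C)[C@@H]1C=C(C)[C@@H](OC(=O)CCCCCCC)C[C@H]1C(C)=C | intermediate
22 | C16 B-alkyl-9-borabicyclo[3.3.1]nonane adduct of 21 (C15 as in 23) | C=C(Br)CCC[C@](C)(O)[C@@H](O[Si](C)(C)C(C)(C)C)[C@@H]1C=C(C)[C@@H](OC(=O)CCCCCCC)C[C@H]1[C@@H](C)CB3C4CCCC3CCC4 | intermediate (not isolated)
23 | (1S,4S,5S)-4-[(1S,2S)-6-bromo-1-(tert-butyldimethylsilyloxy)-2-hydroxy-2-methylhept-6-en-1-yl]-5-[(2R)-1-hydroxypropan-2-yl]-2-methylcyclohex-2-en-1-yl octanoate | C=C(Br)CCC[C@](C)(O)[C@@H](O[Si](C)(C)C(C)(C)C)[C@@H]1C=C(C)[C@@H](OC(=O)CCCCCCC)C[C@H]1[C@@H](C)CO | intermediate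
24 | C16 trifluoromethanesulfonate of 23 | C=C(Br)CCC[C@](C)(O)[C@@H](O[Si](C)(C)C(C)(C)C)[C@@H]1C=C(C)[C@@H](OC(=O)CCCCCCC)C[C@H]1[C@@H](C)COS(=O)(=O)C(F)(F)F | intermediate (not isolated)
25 | (1R,4S,5S,5aS,8S,9aS)-4-(4-bromopent-4-en-1-yl)-5-(tert-butyldimethylsilyloxy)-1,4,7-trimethyl-1,2,4,5,5a,8,9,9a-octahydro-3-benzoxepin-8-yl octanoate | C=C(Br)CCC[C@]2(C)OC[C@H](C)[C@@H]3C[C@H](OC(=O)CCCCCCC)C(C)=C[C@H]3[C@@H]2O[Si](C)(C)C(C)(C)C | intermediate
26 | (1R,4S,5S,5aS,8S,9aS)-4-(4-bromopent-4-en-1-yl)-5-hydroxy-1,4,7-trimethyl-1,2,4,5,5a,8,9,9a-octahydro-3-benzoxepin-8-yl octanoate | C=C(Br)CCC[C@]2(C)OC[C@H](C)[C@@H]3C[C@H](OC(=O)CCCCCCC)C(C)=C[C@H]3[C@@H]2O | intermediate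
27 | (1R,4S,5S,5aS,8S,9aS)-5-hydroxy-1,4,7-trimethyl-4-{4-[(trimethylsilyl)methyl]pent-4-en-1-yl}-1,2,4,5,5a,8,9,9a-octahydro-3-benzoxepin-8-yl octanoate | C[Si](C)(C)CC(=C)CCC[C@]2(C)OC[C@H](C)[C@@H]3C[C@H](OC(=O)CCCCCCC)C(C)=C[C@H]3[C@@H]2O | intermediate
28 | trimethyl orthoformate | COC(OC)OC | starting material
29 | (1R,4S,5S,5aS,8S,9aS)-5-(dimethoxymethoxy)-1,4,7-trimethyl-4-{4-[(trimethylsilyl)methyl]pent-4-en-1-yl}-1,2,4,5,5a,8,9,9a-octahydro-3-benzoxepin-8-yl octanoate | C[Si](C)(C)CC(=C)CCC[C@]2(C)OC[C@H](C)[C@@H]3C[C@H](OC(=O)CCCCCCC)C(C)=C[C@H]3[C@@H]2OC(OC)OC | intermediate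
30 | tricyclic 2-methoxytetrahydrofuran (C9 epimers) carrying the C11/C12 cis-fused 2-heptyl-1,3-dioxolan-2-ylium ion, triflate salt; allylsilane intact | C[Si](C)(C)CC(=C)CCC[C@]2(C)OC[C@H](C)[C@@H]3C[C@H](OC(CCCCCCC)=[O+]5)[C@@]5(C)[C@@H]4[C@H]3[C@@H]2OC4OC.[O-]S(=O)(=O)C(F)(F)F | intermediate (not isolated)
31 | tetracyclic C11/C12 cis-fused 2-heptyl-1,3-dioxolan-2-ylium triflate (rings A–D closed, C7=C19 present) | C=C1CCC[C@]2(C)OC[C@H](C)[C@@H]3C[C@H](OC(CCCCCCC)=[O+]5)[C@@]5(C)[C@@H]4[C@H]3[C@@H]2O[C@H]4C1.[O-]S(=O)(=O)C(F)(F)F | intermediate (not isolated)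
32 | target CNP0286133.1, (1S,2S,3S,9S,10R,11R,12S,14S,15R)-3,16-epoxy-2,9-epoxy-11-hydroxy tetracycle with C7=C19 alkene and C12 octanoate | C=C1CCC[C@]2(C)OC[C@H](C)[C@@H]3C[C@H](OC(=O)CCCCCCC)[C@](C)(O)[C@@H]4[C@H]3[C@@H]2O[C@H]4C1 | target

## Step count and uncertain steps

Total steps: 16. Longest linear sequence: 14 steps (from 4 or from 1 through 11 to 32); the carvone branch is 10 steps.

**Step 16 (bears the label; the risk of the route sits here).** Three processes are most likely to go wrong. The dialkoxycarbenium ion may be too weak an electrophile for the unactivated alkene, so that intermolecular allylation or protodesilylation of the allylsilane consumes the nucleophile before the slow medium-ring closure. The allylic octanoate may ionize before the Prins closure. The tetrahydrofuran oxocarbenium ion may lose a proton to an enol ether.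

Fallback with known chemistry, from 26 back to 32. Here the CH2 of the bromoalkene becomes C19 and C8 is brought in by the aldehyde. Prins cyclization of 26 with (tert-butyldiphenylsilyloxy)acetaldehyde (TMSOTf, CH2Cl2, −78 °C, aqueous work-up, DBU) should give, by the same 5-exo closure and octanoate participation, the 2,5-cis tetrahydrofuran silyl ether F1. TBAF buffered with AcOH gives the primary alcohol F2, and Dess–Martin periodinane the aldehyde F3. An intramolecular Nozaki–Hiyama–Kishi reaction (CrCl2, NiCl2 cat., DMSO, high dilution) between the C7 bromoalkene and the C8 aldehyde closes the oxonane to the allylic alcohol F4 (both C8 epimers are used). Methyl chloroformate and pyridine give the carbonate F5. Formate reduction with zerovalent palladium (Pd(OAc)2, PBu3, HCO2NH4) delivers hydride to the more substituted allyl terminus C8 and leaves the C7=C19 alkene, which gives 32.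

**Step 8.** Poor simple diastereoselection (anti against syn) of the lithium aldol is the main risk, since the weak Felkin preference of the aldehyde opposes the enolate control; incomplete trapping of the aldolate would also allow retro-aldol equilibration.

Fallback from 12 and 11 back to 17. The dicyclohexylboron enolate of carvone itself (Cy2BCl, Et3N, Et2O, −78 °C), which reacts through a tighter closed transition state with higher anti selectivity, is added to 11 to give the enone aldol F6. Silylation (TBSOTf, 2,6-lutidine) and citric acid in MeOH give the enone F7 (C2 OTBS, C3 OH). Nucleophilic epoxidation (H2O2, NaOH, MeOH, 0 °C), now performed after the aldol, gives 17.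

**Step 9.** Slow hydrazone formation at the hindered C10 ketone is the main risk, with competing attack of hydrazine on the epoxide or diimide reduction of the isopropenyl group.

Fallback from 17 back to 19. NaBH4 with CeCl3 gives the epoxy alcohol F8. 1,1′-Thiocarbonyldiimidazole gives the thiocarbonyl imidazolide F9. Bu3SnH with AIBN (toluene, 80 °C) generates the C10 radical, which opens the epoxide to the C12 alkoxy radical and, after hydrogen transfer, gives 19 with the same C12 configuration (radical deoxygenative fragmentation of the Barton–McCombie type).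

**Step 12.** Participation of the C2 silyl ether oxygen in the displacement of the triflate (six-membered ether with loss of the silyl group) may compete with the slower seven-membered closure by the tertiary alcohol; elimination of the triflate is also possible.

Fallback from 23 back to 25. Selective oxidation of the primary alcohol (TEMPO, PhI(OAc)2) gives the hydroxy aldehyde F10, which is in equilibrium with its seven-membered lactol. Intramolecular reductive etherification (Et3SiH, TMSOTf, CH2Cl2, −78 °C) reduces the cyclic oxocarbenium ion and gives 25 without an SN2 step.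

## Further compounds

F1 | step 16 | Prins adduct of 26: tetrahydrofuran with C9 CH2OTBDPS, C11 OH, C12 octanoate, bromoalkene chain (configuration as in 32) | C=C(Br)CCC[C@]2(C)OC[C@H](C)[C@@H]3C[C@H](OC(=O)CCCCCCC)[C@](C)(O)[C@@H]4[C@H]3[C@@H]2O[C@H]4CO[Si](c5ccccc5)(c6ccccc6)C(C)(C)C
F2 | step 16 | primary C8 alcohol from F1 | C=C(Br)CCC[C@]2(C)OC[C@H](C)[C@@H]3C[C@H](OC(=O)CCCCCCC)[C@](C)(O)[C@@H]4[C@H]3[C@@H]2O[C@H]4CO
F3 | step 16 | C8 aldehyde from F2 | C=C(Br)CCC[C@]2(C)OC[C@H](C)[C@@H]3C[C@H](OC(=O)CCCCCCC)[C@](C)(O)[C@@H]4[C@H]3[C@@H]2O[C@H]4C=O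
F4 | step 16 | 8-hydroxy derivative of 32 (C8 epimers) | C=C1CCC[C@]2(C)OC[C@H](C)[C@@H]3C[C@H](OC(=O)CCCCCCC)[C@](C)(O)[C@@H]4[C@H]3[C@@H]2O[C@H]4C1O
F5 | step 16 | C8 methyl carbonate of F4 (C8 epimers) | C=C1CCC[C@]2(C)OC[C@H](C)[C@@H]3C[C@H](OC(=O)CCCCCCC)[C@](C)(O)[C@@H]4[C@H]3[C@@H]2O[C@H]4C1OC(=O)OC
F6 | step 8 | anti aldol of carvone and 11 (enone; C2 OH, C3 OTMS; configuration as in 17) | C=C(Br)CCC[C@](C)(O[Si](C)(C)C)[C@@H](O)[C@@H]1C(=O)C(C)=CC[C@H]1C(C)=C
F7 | step 8 | enone with C2 OTBS and C3 OH | C=C(Br)CCC[C@](C)(O)[C@@H](O[Si](C)(C)C(C)(C)C)[C@@H]1C(=O)C(C)=CC[C@H]1C(C)=C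
F8 | step 9 | C10 epoxy alcohol from 17 (C10 epimers) | C=C(Br)CCC[C@](C)(O)[C@@H](O[Si](C)(C)C(C)(C)C)[C@@H]1C(O)[C@]2(C)O[C@@H]2C[C@H]1C(C)=C
F9 | step 9 | C10 O-(imidazol-1-ylthiocarbonyl) derivative of F8 | C=C(Br)CCC[C@](C)(O)[C@@H](O[Si](C)(C)C(C)(C)C)[C@@H]1C(OC(=S)n3ccnc3)[C@]2(C)O[C@@H]2C[C@H]1C(C)=C
F10 | step 12 | C16 aldehyde from 23 (in equilibrium with the lactol on the C3 hydroxyl) | C=C(Br)CCC[C@](C)(O)[C@@H](O[Si](C)(C)C(C)(C)C)[C@@H]1C=C(C)[C@@H](OC(=O)CCCCCCC)C[C@H]1[C@@H](C)C=O
A1 | alternative 1 | (Z)-oxon-5-ene tetraene: enone at C2, (E)-2-silyloxydiene at C9, C3 OTES, C7 dioxolane | CC(=O)/C=C/[C@@H]1O[C@H](/C=C(C)/C(=C)O[Si](C)(C)C(C)(C)C)CC2(OCCO2)/C=C\C[C@]1(C)O[Si](CC)(CC)CC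
A2 | alternative 2 | carvone-derived cyclohexadienyl 1,2-diol with 2-iodoallyl chain | C=C(I)C[C@H](O)[C@H](O)C1=C[C@H](C(C)=C)CC=C1C
A3 | alternative 2 | Prins–pinacol product: hexahydroisobenzofuran with angular C10 formyl group | C=C(I)C[C@@H]1O[C@H]([C@@](C)(O[Si](C)(C)C(C)(C)C)CCCO[Si](C(C)C)(C(C)C)C(C)C)[C@H]2[C@H](C(C)=C)CC=C(C)[C@@]12C=O
A4 | alternative 3 | oxanorbornane divinyl carbinol (C3 endo-OH, exo-vinyl; C8 exo-alkenyl; ring A exo-fused) | C=C[C@]1(O)[C@H](C(=C)C[Si](C)(C)C)[C@@H]2O[C@H]1[C@@H]3[C@H]2C(C)=CC[C@H]3C(C)=C
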